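Everything rests on removing C10 (briarane numbering, defined below). Ring A (C1, C10–C14) is traced to a cyclopentanone in which quaternary C1 is bonded directly to the C11 carbonyl, and both the C1–C10 and C9–C10 bonds are cut. C10 returns as a one-carbon linchpin from CH2Br2. In one flask a β-oxido carbenoid shifts C1 from C11 to C10, enlarging the five-membered ring to ring A. The C10=C11 enolate released adds to the C9 aldehyde of the finished chloro-lactone/tetrahydropyran half. The step exploits the aldol pattern C11(sp2)–C10(H)–C9(O) beside quaternary C1. Its precursor is a dibromomethyl carbinol of an enzymatically desymmetrised 2,2-disubstituted cyclopentanone. Ring-closing metathesis then closes the oxocane.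

Key step: step 19

Remark on numbering:
- C1 is the quaternary carbon bearing CH3-15; C2 is CHOH; C3 is CHOAc; C4 is CH–O (ether).
- C5 carries the C16 methylene; C6 is CHCl; C7 is CH–O (lactone); C8 is the quaternary carbon bearing the ether O.
- C9 is CHOAc; C10 is CH; C11 carries the C20 methylene; C12 and C13 are CH2; C14 is CHOAc.
- C17 is CH bearing CH3-18; C19 is the lactone C=O.
- On ring A the β face carries CH3-15 and the α face carries C2.

Remark on materials: the named reagents (Tebbe reagent and dimethyldioxirane as stock solutions) are taken as commercial or routinely prepared.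

Step 1
Reactants: 1 2-methylcyclopentane-1,3-dione
Product: 2 2-allyl-2-methylcyclopentane-1,3-dione
Conditions: allyl bromide, NaOH, H2O, rt
Reagents that add atoms: allyl bromide, C=CCBr
Why: C-alkylation of the stabilised 1,3-dione enolate with an allylic halide is the standard entry to 2,2-disubstituted cyclopentane-1,3-diones; C1 is still prochiral.

Step 2
Reactants: 2 2-allyl-2-methylcyclopentane-1,3-dione
Product: 3 (2S,3S)-2-allyl-3-hydroxy-2-methylcyclopentan-1-one
Conditions: NADPH-dependent ketoreductase (baker's-yeast type), NADP+ (cat.), i-PrOH, phosphate buffer pH 7, 30 °C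
Reagents that add atoms: none
Why: Enzymatic desymmetrisation by a ketoreductase reduces one enantiotopic carbonyl from one face, which sets C14 and thereby quaternary C1, with OH cis to allyl and trans to CH3-15.

Step 3
Reactants: 3 (2S,3S)-2-allyl-3-hydroxy-2-methylcyclopentan-1-one
Product: 4 TBS ether of 3
Conditions: TBSCl, imidazole, DMF, rt
Reagents that add atoms: tert-butyldimethylsilyl chloride, CC(C)(C)[Si](C)(C)Cl
Why: Standard silylation masks the C14 hydroxyl against the organolithium steps; no stereocentre is touched.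

Step 4
Reactants: 4 TBS ether of 3
Product: 5 (E)-propenyl ketone
Conditions: RuHCl(CO)(PPh3)3 (5 mol %), toluene, 110 °C
Reagents that add atoms: none
Why: Ruthenium hydride-catalysed olefin isomerisation moves the double bond one position to the internal alkene C2=C and stops there, because C1 bears no hydrogen.

Step 5
Reactants: 5 (E)-propenyl ketone
Product: 6 dibromomethyl carbinol
Conditions: CH2Br2, LiN(i-Pr)2, THF, −78 °C; H2O
Reagents that add atoms: dibromomethane, BrCBr
Why: 1,2-addition of dibromomethyllithium, generated in the presence of the ketone, should occur from the CH3-15 face, opposite to propenyl and OTBS; the new C11 carbinol centre is erased in step 19.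

Step 6
Reactants: 7 furfuryl alcohol
Product: 8 2-(tert-butyldiphenylsilyloxymethyl)furan
Conditions: TBDPSCl, imidazole, DMF, rt
Reagents that add atoms: tert-butyldiphenylsilyl chloride, CC(C)(C)[Si](Cl)(c1ccccc1)c1ccccc1
Why: Standard silylation of the primary alcohol (future C9–O) with an acid- and base-robust group.

Step 7
Reactants: 8 2-(tert-butyldiphenylsilyloxymethyl)furan
Product: 10 racemic furyl carbinol, via 5-lithiofuran 9 (not isolated)
Conditions: n-BuLi, THF, −78 to 0 °C; TBSOCH2CHO, −78 °C; H2O
Reagents that add atoms: (tert-butyldimethylsilyloxy)acetaldehyde, CC(C)(C)[Si](C)(C)OCC=O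
Why: α-lithiation of the furan at its free α-position (future C5) and addition to the aldehyde forms the C4–C5 bond; C4 is racemic at this stage.

Step 8
Reactants: 10 racemic furyl carbinol
Product: 11 pyranone hemiketal
Conditions: Ti(OiPr)4 (20 mol %), L-(+)-diisopropyl tartrate (24 mol %), t-BuOOH (0.5 equiv), 4 Å MS, CH2Cl2, −20 °C
Reagents that add atoms: tert-butyl hydroperoxide, CC(C)(C)OO
Why: Sharpless kinetic resolution of a 2-furyl carbinol oxidises the furan of the (S)-alcohol much faster, and the ene-dione closes to the pyranone (Achmatowicz rearrangement), so C4 enters in one enantiomeric series while the (R)-alcohol stays behind.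

Step 9
Reactants: 12 propionic acid
Product: 14 bis(trimethylsilyl) ketene acetal, via dilithium enediolate 13 (not isolated)
Conditions: LiN(i-Pr)2 (2.1 equiv), THF, 0 °C; Me3SiCl (2.2 equiv)
Reagents that add atoms: chlorotrimethylsilane, C[Si](C)(C)Cl
Why: Double deprotonation and double O-silylation of a carboxylic acid give a geometry-free C17–C19 nucleophile.

Step 10
Reactants: 11 pyranone hemiketal; 14 bis(trimethylsilyl) ketene acetal
Product: 15 enone acid
Conditions: TMSOTf (20 mol %), CH2Cl2, −78 °C; aq. citric acid
Reagents that add atoms: none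
Why: C-glycosidation of an Achmatowicz pyranone: the tertiary hemiketal ionises to the cyclic oxocarbenium ion, the ketene acetal attacks C8 axially anti to the C4 side chain (2,6-trans, C9 cis to C3), and an open antiperiplanar transition state that keeps CH3-18 away from the C9H2OSi branch sets C17.

Step 11
Reactants: 15 enone acid
Product: 17 hydroxy keto lactone, via epoxy acid 16 (not isolated)
Conditions: dimethyldioxirane, acetone, 0 °C to rt; camphorsulfonic acid (cat.), CH2Cl2
Reagents that add atoms: dimethyldioxirane, CC1(C)OO1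
Why: Neutral dioxirane epoxidation of the only C=C from the face opposite to the axial C17 branch, then acid-catalysed 5-exo opening at C7 by the carboxylic acid with inversion, gives the cis-fused γ-lactone (C7) and leaves the C6 hydroxyl trans to O7.

Step 12
Reactants: 17 hydroxy keto lactone
Product: 18 chloro keto lactone
Conditions: SOCl2, pyridine, CH2Cl2, −20 to 0 °C
Reagents that add atoms: thionyl chloride, O=S(Cl)Cl
Why: Thionyl chloride–pyridine replaces the secondary α-ketol hydroxyl by chloride with inversion (SN2, accelerated by the adjacent carbonyl), which places Cl at C6 cis to O7 as in the target.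

Step 13
Reactants: 18 chloro keto lactone
Product: 19 C5-methylene bis-silyl ether
Conditions: Tebbe reagent Cp2Ti(μ-CH2)(μ-Cl)AlMe2 (1.2 equiv), pyridine (cat.), THF–toluene, −40 to 0 °C
Reagents that add atoms: Tebbe reagent, C[Al-]1(C)C[Ti](C2C=CC=C2)(C2C=CC=C2)[Cl+]1
Why: Tebbe methylenation uses a non-basic titanium methylidene that reacts with ketones faster than with lactones and does not enolise the α-chloro ketone, so C4 and C6 stay intact.

Step 14
Reactants: 19 C5-methylene bis-silyl ether
Product: 20 C3 alcohol
Conditions: HF·pyridine, pyridine, THF, 0 °C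
Reagents that add atoms: none
Why: Buffered fluoride cleaves the unhindered primary TBS ether much faster than the neopentyl primary TBDPS ether.

Step 15
Reactants: 20 C3 alcohol
Product: 21 C3 aldehyde
Conditions: Dess–Martin periodinane, NaHCO3, CH2Cl2, 0 °C
Reagents that add atoms: none
Why: Neutral hypervalent-iodine oxidation gives the α-alkoxy aldehyde without epimerising C4; it is used at once.

Step 16
Reactants: 21 C3 aldehyde
Product: 22 C4-vinyl silyl ether
Conditions: Tebbe reagent Cp2Ti(μ-CH2)(μ-Cl)AlMe2 (1.1 equiv), THF, −78 to −20 °C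
Reagents that add atoms: Tebbe reagent, C[Al-]1(C)C[Ti](C2C=CC=C2)(C2C=CC=C2)[Cl+]1
Why: The non-basic methylenation is fastest on the aldehyde, leaves the lactone alone, and avoids epimerisation or double-bond migration at the doubly allylic C4.

Step 17
Reactants: 22 C4-vinyl silyl ether
Product: 23 C9 alcohol
Conditions: HF·pyridine, THF, rt
Reagents that add atoms: none
Why: Unbuffered fluoride removes the remaining silyl ether; lactone, allylic chloride and alkenes are inert to it.

Step 18
Reactants: 23 C9 alcohol
Product: 24 C9 aldehyde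
Conditions: Dess–Martin periodinane, NaHCO3, CH2Cl2, rt
Reagents that add atoms: none
Why: Oxidation of the neopentyl primary alcohol gives an aldehyde on quaternary C8 that has no α-hydrogen and cannot epimerise.

Step 19
Reactants: 6 dibromomethyl carbinol; 24 C9 aldehyde
Product: 28 aldol adduct, via β-oxido carbenoid 25 (not isolated), via ring-enlarged lithium enolate 26 (not isolated), via titanium enolate 27 (not isolated)
Conditions: n-BuLi (2.1 equiv), THF, −95 to −20 °C; ClTi(OiPr)3, −78 °C; 24, −78 °C; aq. NH4Cl
Reagents that add atoms: none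
Why: n-BuLi deprotonates the carbinol and exchanges one bromine to give β-oxido carbenoid 25, in which loss of LiBr is concerted with a 1,2-shift of the ring bond C11–C1 onto C10; this enlarges the five-membered ring (C1, C11–C14) to six-membered ring A and releases lithium enolate 26 with its double bond fixed between C10 and C11. The closest known reaction type is the β-oxido carbenoid ring enlargement of cycloalkanones, in which the more substituted α-carbon migrates with retention and the enolate can be trapped, followed here by a titanium-enolate aldol addition. No further ring is closed: the only ring event is the one-carbon insertion, a 1,2-shift and not a cyclisation. C1 and C14 are carried over unchanged; C10 is set by axial attack of aldehyde 24 on the β face of the enolate half-chair, anti to the pseudo-axial propenyl group and away from OTBS, and C9 by the syn preference of triisopropoxytitanium enolates of cyclic ketones together with a Cornforth-type approach to the α-alkoxy aldehyde. The step needs migration of C1 rather than C12, secured by the quaternary and allylic nature of C1, and attack on the aldehyde rather than on the lactone or allylic chloride, secured by the low basicity of titanium enolate 27 at −78 °C.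

Step 20
Reactants: 28 aldol adduct
Product: 29 C9,C14-diol
Conditions: HF (48 % aq.), MeCN, 0 °C to rt
Reagents that add atoms: none
Why: Acidic fluoride removes the hindered secondary TBS ether without the base that would trigger retro-aldol cleavage or C10 epimerisation.

Step 21
Reactants: 29 C9,C14-diol
Product: 30 C9,C14-diacetate
Conditions: Ac2O, DMAP (cat.), pyridine, CH2Cl2, 0 °C to rt
Reagents that add atoms: acetic anhydride, CC(=O)OC(C)=O
Why: Nucleophile-catalysed acylation installs two of the three final acetates on the only free hydroxyls and blocks the retro-aldol path.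

Step 22
Reactants: 30 C9,C14-diacetate
Product: 31 bridged oxocene
Conditions: second-generation Hoveyda–Grubbs catalyst (H2IMes)Cl2Ru(=CH-C6H4-2-O-i-Pr) (10 mol %), toluene (1 mM), 80 °C, Ar sparge
Reagents that add atoms: none
Why: Ring-closing metathesis to an eight-membered cyclic ether: the catalyst loads on the unhindered C4 vinyl group and closes onto the propenyl group with loss of propene, the chloride-flanked 1,1-disubstituted C5=C16 alkene is inert, and the ring size enforces the Z alkene C2=C3.

Step 23
Reactants: 31 bridged oxocene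
Product: 32 C2,C3-cis-diol
Conditions: OsO4 (5 mol %), N-methylmorpholine N-oxide, acetone–H2O, 0 °C to rt
Reagents that add atoms: N-methylmorpholine N-oxide, C[N+]1([O-])CCOCC1; water, O
Why: Upjohn dihydroxylation attacks the strained cis-alkene, not the electron-poor hindered C5 methylene, from the face turned toward the one-atom oxygen bridge and away from the C5–C7 bridge, which sets C3 as in the target; the C2 centre formed with it is corrected in steps 26 and 27.

Step 24
Reactants: 32 C2,C3-cis-diol
Product: 33 C3 acetate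
Conditions: Ac2O (1.1 equiv), pyridine, CH2Cl2, 0 °C
Reagents that add atoms: acetic anhydride, CC(=O)OC(C)=O
Why: Steric differentiation: the C3 hydroxyl between two CH groups is acylated faster than the neopentyl C2 hydroxyl next to quaternary C1.

Step 25
Reactants: 33 C3 acetate
Product: 34 2-epi-target
Conditions: Tebbe reagent Cp2Ti(μ-CH2)(μ-Cl)AlMe2 (2.5 equiv), pyridine (cat.), THF–toluene, −40 to 0 °C
Reagents that add atoms: Tebbe reagent, C[Al-]1(C)C[Ti](C2C=CC=C2)(C2C=CC=C2)[Cl+]1
Why: Tebbe methylenation of the only ketone (C11) is non-basic, so the β-acetoxy group at C9 is not eliminated and C10 is not epimerised; esters react more slowly at this temperature.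

Step 26
Reactants: 34 2-epi-target
Product: 35 C2 ketone
Conditions: Dess–Martin periodinane, NaHCO3, CH2Cl2, rt
Reagents that add atoms: none
Why: The only free hydroxyl is oxidised under neutral conditions that do not epimerise the α-acetoxy centre C3.

Step 27
Reactants: 35 C2 ketone
Product: 36 CNP0248899.1 (target)
Conditions: NaBH4, CeCl3·7H2O, MeOH–CH2Cl2, −78 °C; AcOH
Reagents that add atoms: none
Why: Luche-type 1,2-reduction delivers hydride from the exposed oxygen-bridge face, in line with the polar Felkin–Anh model for an α-acyloxy ketone (syn diol), so the C2 hydroxyl ends on the inner face (2,3-threo); the cerium salt keeps the medium non-basic and suppresses acetyl migration.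

Compound list

1 | 2-methylcyclopentane-1,3-dione | CC1C(=O)CCC1=O | starting material
2 | 2-allyl-2-methylcyclopentane-1,3-dione | C=CCC1(C)C(=O)CCC1=O | intermediate
3 | (2S,3S)-2-allyl-3-hydroxy-2-methylcyclopentan-1-one (OH cis to allyl) | O=C1CC[C@H](O)[C@]1(C)CC=C | intermediate
4 | (2S,3S)-2-allyl-3-(tert-butyldimethylsilyloxy)-2-methylcyclopentan-1-one | O=C1CC[C@H](O[Si](C)(C)C(C)(C)C)[C@]1(C)CC=C | intermediate
5 | (2S,3S)-3-(tert-butyldimethylsilyloxy)-2-methyl-2-[(E)-prop-1-enyl]cyclopentan-1-one | O=C1CC[C@H](O[Si](C)(C)C(C)(C)C)[C@]1(C)/C=C/C | intermediate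
6 | 1-(dibromomethyl) carbinol of 5 (CHBr2 cis to CH3-15, OH cis to propenyl and OTBS) | BrC(Br)[C@@]1(O)CC[C@H](O[Si](C)(C)C(C)(C)C)[C@]1(C)/C=C/C | intermediate
7 | furfuryl alcohol | OCc1ccco1 | starting material
8 | 2-(tert-butyldiphenylsilyloxymethyl)furan | CC(C)(C)[Si](c1ccccc1)(c1ccccc1)OCc1ccco1 | intermediate
9 | 5-lithio derivative of 8 | [Li]c1ccc(CO[Si](c2ccccc2)(c2ccccc2)C(C)(C)C)o1 | intermediate
10 | racemic 2-(TBSO)-1-[5-(TBDPSO-methyl)furan-2-yl]ethanol | CC(C)(C)[Si](C)(C)OCC(O)c1ccc(CO[Si](c2ccccc2)(c2ccccc2)C(C)(C)C)o1 | intermediate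
11 | 6-hydroxy-2H-pyran-3(6H)-one, C4 configured as in the target, bearing C3H2OTBS at C4 and C9H2OTBDPS at hemiketal carbon C8 (anomers) | CC(C)(C)[Si](C)(C)OC[C@@H]1OC(O)(CO[Si](c2ccccc2)(c2ccccc2)C(C)(C)C)C=CC1=O | intermediate
12 | propionic acid | CCC(=O)O | starting material
13 | dilithium enediolate of propionic acid | CC=C(O[Li])O[Li] | intermediate
14 | 1,1-bis(trimethylsilyloxy)prop-1-ene | CC=C(O[Si](C)(C)C)O[Si](C)(C)C | intermediate
15 | enone acid: 2,6-trans-dihydropyranone with quaternary C8 (C9H2OTBDPS cis to the C4 side chain, C17H(CH3)CO2H trans), C17 as in the target | CC(C)(C)[Si](c1ccccc1)(c1ccccc1)OC[C@]2(O[C@@H](CO[Si](C)(C)C(C)(C)C)C(=O)C=C2)[C@@H](C)C(=O)O | intermediate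
16 | C6,C7-epoxy acid (epoxide cis to C9, trans to C17) | CC(C)(C)[Si](c1ccccc1)(c1ccccc1)OC[C@]2(O[C@@H](CO[Si](C)(C)C(C)(C)C)C(=O)[C@H]3O[C@H]32)[C@@H](C)C(=O)O | intermediate
17 | hydroxy keto lactone: cis-fused γ-lactone/pyran-3-one, C6–OH trans to O7 | CC(C)(C)[Si](c1ccccc1)(c1ccccc1)OC[C@@]23O[C@@H](CO[Si](C)(C)C(C)(C)C)C(=O)[C@@H](O)[C@@H]2OC(=O)[C@@H]3C | intermediate
18 | chloro keto lactone, C6–Cl cis to O7 | CC(C)(C)[Si](c1ccccc1)(c1ccccc1)OC[C@@]23O[C@@H](CO[Si](C)(C)C(C)(C)C)C(=O)[C@H](Cl)[C@@H]2OC(=O)[C@@H]3C | intermediate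
19 | C5-methylene chloro lactone, C3–OTBS, C9–OTBDPS | CC(C)(C)[Si](c1ccccc1)(c1ccccc1)OC[C@@]23O[C@@H](CO[Si](C)(C)C(C)(C)C)C(=C)[C@H](Cl)[C@@H]2OC(=O)[C@@H]3C | intermediate
20 | C3 primary alcohol | CC(C)(C)[Si](c1ccccc1)(c1ccccc1)OC[C@@]23O[C@@H](CO)C(=C)[C@H](Cl)[C@@H]2OC(=O)[C@@H]3C | intermediate
21 | C3 aldehyde | CC(C)(C)[Si](c1ccccc1)(c1ccccc1)OC[C@@]23O[C@@H](C=O)C(=C)[C@H](Cl)[C@@H]2OC(=O)[C@@H]3C | intermediate
22 | C4-vinyl chloro lactone, C9–OTBDPS | CC(C)(C)[Si](c1ccccc1)(c1ccccc1)OC[C@@]23O[C@@H](C=C)C(=C)[C@H](Cl)[C@@H]2OC(=O)[C@@H]3C | intermediate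
23 | C9 primary alcohol | OC[C@@]23O[C@@H](C=C)C(=C)[C@H](Cl)[C@@H]2OC(=O)[C@@H]3C | intermediate
24 | C9 aldehyde (C4, C6, C7, C8, C17 as in the target) | O=C[C@@]23O[C@@H](C=C)C(=C)[C@H](Cl)[C@@H]2OC(=O)[C@@H]3C | intermediate
25 | β-oxido carbenoid (lithium alkoxide, C10 bearing H, Br, Li) | [Li]C(Br)[C@@]1(O[Li])CC[C@H](O[Si](C)(C)C(C)(C)C)[C@]1(C)/C=C/C | intermediate
26 | ring-enlarged lithium enolate (ring A, C10=C11) | [Li]OC1=C[C@@](C)(/C=C/C)[C@@H](O[Si](C)(C)C(C)(C)C)CC1 | intermediate
27 | triisopropoxytitanium enolate of ring A | CC(C)O[Ti](OC(C)C)(OC(C)C)OC1=C[C@@](C)(/C=C/C)[C@@H](O[Si](C)(C)C(C)(C)C)CC1 | intermediate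
28 | aldol adduct: ring A ketone (C11=O), 14α-OTBS, 1β-CH3, 1α-(E)-propenyl, 10β-C9H(OH) joined to C8; C9, C10 as in the target | O=C1CC[C@H](O[Si](C)(C)C(C)(C)C)[C@](C)(/C=C/C)[C@H]1[C@H](O)[C@@]23O[C@@H](C=C)C(=C)[C@H](Cl)[C@@H]2OC(=O)[C@@H]3C | intermediate
29 | C9,C14-diol | O=C1CC[C@H](O)[C@](C)(/C=C/C)[C@H]1[C@H](O)[C@@]23O[C@@H](C=C)C(=C)[C@H](Cl)[C@@H]2OC(=O)[C@@H]3C | intermediate
30 | C9,C14-diacetate | O=C1CC[C@H](OC(C)=O)[C@](C)(/C=C/C)[C@H]1[C@H](OC(C)=O)[C@@]23O[C@@H](C=C)C(=C)[C@H](Cl)[C@@H]2OC(=O)[C@@H]3C | intermediate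
31 | bridged oxocene, (Z)-C2=C3, C11 ketone | O=C1CC[C@H](OC(C)=O)[C@@]2(C)[C@H]1[C@H](OC(C)=O)[C@@]13O[C@H](C(=C)[C@H](Cl)[C@@H]1OC(=O)[C@@H]3C)/C=C\2 | intermediate
32 | C2,C3-cis-diol (C3 as in the target, C2 epimeric) | O=C1CC[C@H](OC(C)=O)[C@@]2(C)[C@H]1[C@H](OC(C)=O)[C@@]13O[C@H](C(=C)[C@H](Cl)[C@@H]1OC(=O)[C@@H]3C)[C@@H](O)[C@H]2O | intermediate
33 | C3,C9,C14-triacetate, C2–OH epimeric, C11 ketone | O=C1CC[C@H](OC(C)=O)[C@@]2(C)[C@H]1[C@H](OC(C)=O)[C@@]13O[C@H](C(=C)[C@H](Cl)[C@@H]1OC(=O)[C@@H]3C)[C@@H](OC(C)=O)[C@H]2O | intermediate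
34 | 2-epi-target (C11=C20 installed) | C=C1CC[C@H](OC(C)=O)[C@@]2(C)[C@H]1[C@H](OC(C)=O)[C@@]13O[C@H](C(=C)[C@H](Cl)[C@@H]1OC(=O)[C@@H]3C)[C@@H](OC(C)=O)[C@H]2O | intermediate
35 | C2 ketone | C=C1CC[C@H](OC(C)=O)[C@@]2(C)[C@H]1[C@H](OC(C)=O)[C@@]13O[C@H](C(=C)[C@H](Cl)[C@@H]1OC(=O)[C@@H]3C)[C@@H](OC(C)=O)C2=O | intermediate
36 | CNP0248899.1 | C=C1CC[C@H](OC(C)=O)[C@@]2(C)[C@H]1[C@H](OC(C)=O)[C@@]13O[C@H](C(=C)[C@H](Cl)[C@@H]1OC(=O)[C@@H]3C)[C@@H](OC(C)=O)[C@@H]2O | target

Total step count: 27. Longest linear sequence: 21 steps (7 to 36: steps 6–8 and 10–27).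

Steps most likely to fail

Step 19. Several processes could defeat it:
- competing migration of C12;
- proton transfer to the hindered enolate before the C9–C10 bond forms between two neopentyl centres;
- retro-aldol cleavage on warming;
- erosion of the syn selectivity.

The fallback separates ring enlargement from coupling and changes the bond-forming mode. It sets out from 6. The carbenoid rearrangement (n-BuLi, THF) is quenched with Me3SiCl to isolate the ring-A trimethylsilyl enol ether F1. This is joined to aldehyde 24 in a Mukaiyama aldol addition (BF3·OEt2, CH2Cl2, −78 °C). The open transition state is syn-selective and the addition is not reversible under these conditions. The fallback comes back to the route at 28.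

Step 22. Initiation at the neopentyl propenyl group may be slow. The tetrahydropyran must reach the conformer with both arms axial, which costs strain. Oligomerisation could then outrun closure.

The fallback replaces olefin metathesis by reductive carbonyl coupling and sets out from 30. Johnson–Lemieux cleavage (OsO4 cat., NaIO4, 2,6-lutidine, dioxane–H2O) of the vinyl and propenyl groups gives the C2,C3-dialdehyde F2; the chloride-flanked C5 methylene is the least reactive alkene. A pinacol cyclisation with SmI2 (THF, −78 °C) through the chelated bis-ketyl should give the cis-diol. The fallback comes back to the route at 32 and bypasses 31.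

Step 13. β-Elimination of the lactone carboxylate, loss of chloride from the α-chloro-β-acyloxy ketone, or methylenation of the lactone could compete.

The fallback inverts the order of the two operations and sets out from 17. The α-hydroxy ketone is methylenated first with excess Cp2TiMe2 (toluene, 65 °C), the hydroxyl being carried as its titanium alkoxide, to give the allylic alcohol F3. Chloride is then introduced with inversion by an Appel reaction (Ph3P, CCl4, CH2Cl2). The fallback comes back to the route at 19.

Further compounds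
F1 | step 19 | ring-A trimethylsilyl enol ether (C10=C11) | C[Si](C)(C)OC1=C[C@@](C)(/C=C/C)[C@@H](O[Si](C)(C)C(C)(C)C)CC1
F2 | step 22 | C2,C3-dialdehyde derived from 30 | O=C1CC[C@H](OC(C)=O)[C@](C)(C=O)[C@H]1[C@H](OC(C)=O)[C@@]23O[C@@H](C=O)C(=C)[C@H](Cl)[C@@H]2OC(=O)[C@@H]3C
F3 | step 13 | C5-methylene C6 allylic alcohol (OH trans to O7) | CC(C)(C)[Si](c1ccccc1)(c1ccccc1)OC[C@@]23O[C@@H](CO[Si](C)(C)C(C)(C)C)C(=C)[C@@H](O)[C@@H]2OC(=O)[C@@H]3C
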